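The depside is cut at its aryl ester into a ring B acid, drawn from atraric acid, and a ring A phenol. The plan rests on assembling hexasubstituted ring A from two acyclic pieces. In ring A the C3 methyl sits between two oxygenated carbons (C2, C4), the 1,3-dioxygenation of a β-keto ester. The adjacent C1 ester/C6 methyl pair is a butynoate in disguise. One (4+2) benzannulation forges C1–C2 and C5–C6, closes the ring and, after loss of methanol and desilylation, sets all six substituents. Its diene is a penta-1,3-diene with a methoxy(silyloxy) ketene acetal terminus, a 2-methyl, a 3-silyloxy group and a methyl-capped CH terminus.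

Key step: step 3

Remark on the chemistry: the silyl enol ether and the diene are drawn as single geometric isomers, and the cycloadduct as the racemic isomer expected from suprafacial addition. Isomer mixtures would be carried on unchanged, because all of these features vanish when ring A becomes aromatic, and the target has no stereocentre.

Numbering: each ring is numbered from its carboxyl-bearing carbon (C1), with primes for ring B.

Step 1
Reactants: 1 methyl 2-methyl-3-oxopentanoate (racemic)
Product: 2 methyl (E)-2-methyl-3-(trimethylsilyloxy)pent-2-enoate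
Conditions: Me3SiCl (1.5 equiv), Et3N (1.6 equiv), toluene, rt, 2–3 d; filtration, distillation
Reagents that add atoms: chlorotrimethylsilane, C[Si](C)(C)Cl
Why: Silyl enol ether formation by soft enolization of a β-keto ester; the amine removes the acidic C2 proton and the hard silicon electrophile is taken up on the ketone oxygen.

Step 2
Reactants: 2 methyl (E)-2-methyl-3-(trimethylsilyloxy)pent-2-enoate
Product: 4 (1Z,3Z)-1-methoxy-2-methyl-1,3-bis(trimethylsilyloxy)penta-1,3-diene, via lithium dienolate 3 (not isolated)
Conditions: LiN(iPr)2 (1.3 equiv, commercial solution), THF, −78 °C, 1 h; Me3SiCl (1.5 equiv), −78 °C to rt; hexane, filtration under Ar, used fresh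
Reagents that add atoms: chlorotrimethylsilane, C[Si](C)(C)Cl
Why: Kinetic γ-deprotonation of the enoate at the C4 methylene (the only position giving an ester-conjugated anion) followed by O-silylation to the silyl ketene acetal, the standard second stage for 1-alkoxy-1,3-bis(silyloxy)dienes; allylic strain against the C2 methyl should turn the terminal methyl outward, cis to the silyloxy group.

Step 3
Reactants: 4 (1Z,3Z)-1-methoxy-2-methyl-1,3-bis(trimethylsilyloxy)penta-1,3-diene; 5 methyl but-2-ynoate
Product: 8 methyl 2,4-dihydroxy-3,5,6-trimethylbenzoate, via cyclohexadiene cycloadduct 6 (not isolated), via bis(silyl) resorcylate 7 (not isolated)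
Conditions: 4 (2.5 equiv), neat, sealed tube, Ar, 140 °C, 24–48 h; then 1 M HCl, THF, rt
Reagents that add atoms: none
Why: This is a normal-electron-demand Diels–Alder benzannulation of an alkoxy-bis(silyloxy)diene with an acetylenic ester, a known entry to 2,4-dihydroxybenzoates. The three oxygen donors place the largest HOMO coefficient on the methyl-bearing CH terminus, which bonds to the electrophilic β carbon of 5 (C5–C6) and leaves the ketene acetal carbon for the α carbon (C1–C2); a stepwise Mukaiyama–Michael addition followed by 6-exo-trig collapse of the allenolate onto the silyloxycarbenium carbon gives the same pairing. Ring A is thus closed in an intermolecular (4+2) mode, with both new ring bonds made between the two components. Adduct 6 carries a mixed ketal carbon (C2) across the ring from the C5–H, so 1,4-elimination of methanol should give arene 7, and dilute acid then strips both silyl groups and aromatizes any surviving 6 through its dienone. The two sp3 centres of 6 are transient and no stereocentre remains, so facial and endo/exo selectivity are irrelevant; regioselectivity is the only requirement, and the polarity match of the two components secures it. The outward terminal methyl of the (3Z) diene keeps the s-cis conformer accessible, while excess diene, absence of solvent and heat answer the low reactivity of a β-methylated ynoate.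

Step 4
Reactants: 9 methyl 2,4-dihydroxy-3,6-dimethylbenzoate (atraric acid)
Product: 10 methyl 5-chloro-2,4-dihydroxy-3,6-dimethylbenzoate
Conditions: SO2Cl2 (1.0 equiv), CH2Cl2–Et2O, 0 °C to rt
Reagents that add atoms: sulfuryl chloride, O=S(=O)(Cl)Cl
Why: Electrophilic aromatic chlorination; C5 is the only unsubstituted ring carbon and is activated ortho to the C4 hydroxyl and para to the C2 hydroxyl, so one equivalent of reagent has a single site to attack.

Step 5
Reactants: 10 methyl 5-chloro-2,4-dihydroxy-3,6-dimethylbenzoate
Product: 11 methyl 4-benzyloxy-5-chloro-2-hydroxy-3,6-dimethylbenzoate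
Conditions: BnBr (1.05 equiv), K2CO3 (1.2 equiv), acetone, reflux
Reagents that add atoms: benzyl bromide, BrCc1ccccc1
Why: Williamson ether synthesis; the C2 hydroxyl is locked in a hydrogen bond to the ester carbonyl, whereas the C4 hydroxyl, acidified by the para ester and the ortho chlorine, is ionized and alkylated selectively by a limited amount of halide.

Step 6
Reactants: 11 methyl 4-benzyloxy-5-chloro-2-hydroxy-3,6-dimethylbenzoate
Product: 12 methyl 4-benzyloxy-5-chloro-2-methoxy-3,6-dimethylbenzoate
Conditions: MeI (3 equiv), K2CO3 (2 equiv), DMF, 50 °C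
Reagents that add atoms: iodomethane, CI
Why: Williamson O-methylation of the remaining chelated phenol under more forcing conditions, with no other acidic site left in the molecule.

Step 7
Reactants: 12 methyl 4-benzyloxy-5-chloro-2-methoxy-3,6-dimethylbenzoate
Product: 14 4-benzyloxy-5-chloro-2-methoxy-3,6-dimethylbenzoic acid, via potassium carboxylate 13 (not isolated)
Conditions: KOH (10 equiv), DMSO–H2O, 95 °C; then 2 M HCl, 0 °C
Reagents that add atoms: potassium hydroxide, [K+].[OH-]
Why: Saponification (BAc2) of a di-ortho-substituted benzoate with poorly solvated hydroxide in aqueous DMSO, the usual remedy for such hindrance; both ethers and the unactivated aryl chloride (meta to the carboxyl) tolerate it, and cold acidification avoids decarboxylation.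

Step 8
Reactants: 14 4-benzyloxy-5-chloro-2-methoxy-3,6-dimethylbenzoic acid; 8 methyl 2,4-dihydroxy-3,5,6-trimethylbenzoate
Product: 16 methyl 4-[(4-benzyloxy-5-chloro-2-methoxy-3,6-dimethylbenzoyl)oxy]-2-hydroxy-3,5,6-trimethylbenzoate, via mixed trifluoroacetic anhydride 15 (not isolated)
Conditions: (CF3CO)2O (4 equiv), toluene, 0 °C to rt; aq NaHCO3 work-up
Reagents that add atoms: none
Why: Depside esterification through a mixed trifluoroacetic anhydride; the electron-rich di-ortho-substituted acid ionizes readily to a linear acylium ion that evades the steric block, fully substituted ring A rules out Friedel–Crafts C-acylation, and the ester-chelated C2 hydroxyl stays passive so that the C4 hydroxyl is the one acylated.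

Step 9
Reactants: 16 methyl 4-[(4-benzyloxy-5-chloro-2-methoxy-3,6-dimethylbenzoyl)oxy]-2-hydroxy-3,5,6-trimethylbenzoate
Product: 17 methyl 4-[(5-chloro-4-hydroxy-2-methoxy-3,6-dimethylbenzoyl)oxy]-2-hydroxy-3,5,6-trimethylbenzoate (CNP0121273.0)
Conditions: H2 (1 atm), 10% Pd/C, EtOAc, rt, stopped after uptake of one equivalent of H2
Reagents that add atoms: none
Why: Catalytic hydrogenolysis of a benzyl aryl ether; in neutral ethyl acetate without base, benzylic C–O cleavage should be much faster than reduction of the hindered aryl C–Cl bond, and both esters are inert.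

Compound list
1 | methyl 2-methyl-3-oxopentanoate (racemic) | CCC(=O)C(C)C(=O)OC | starting material
2 | methyl (E)-2-methyl-3-(trimethylsilyloxy)pent-2-enoate | CC/C(O[Si](C)(C)C)=C(/C)C(=O)OC | intermediate
3 | lithium 1-methoxy-2-methyl-3-(trimethylsilyloxy)penta-1,3-dien-1-olate | C/C=C(O[Si](C)(C)C)/C(C)=C(/OC)[O-].[Li+] | intermediate
4 | (1Z,3Z)-1-methoxy-2-methyl-1,3-bis(trimethylsilyloxy)penta-1,3-diene | C/C=C(O[Si](C)(C)C)/C(C)=C(/OC)O[Si](C)(C)C | intermediate
5 | methyl but-2-ynoate | CC#CC(=O)OC | starting material
6 | methyl 6-methoxy-2,3,5-trimethyl-4,6-bis(trimethylsilyloxy)cyclohexa-1,4-diene-1-carboxylate (racemic, 3-methyl cis to 6-methoxy) | COC(=O)C1=C(C)[C@@H](C)C(O[Si](C)(C)C)=C(C)[C@]1(OC)O[Si](C)(C)C | intermediate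
7 | methyl 3,5,6-trimethyl-2,4-bis(trimethylsilyloxy)benzoate | COC(=O)c1c(C)c(C)c(O[Si](C)(C)C)c(C)c1O[Si](C)(C)C | intermediate
8 | methyl 2,4-dihydroxy-3,5,6-trimethylbenzoate | COC(=O)c1c(C)c(C)c(O)c(C)c1O | intermediate
9 | methyl 2,4-dihydroxy-3,6-dimethylbenzoate (atraric acid) | COC(=O)c1c(C)cc(O)c(C)c1O | starting material
10 | methyl 5-chloro-2,4-dihydroxy-3,6-dimethylbenzoate | COC(=O)c1c(C)c(Cl)c(O)c(C)c1O | intermediate
11 | methyl 4-benzyloxy-5-chloro-2-hydroxy-3,6-dimethylbenzoate | COC(=O)c1c(C)c(Cl)c(OCc2ccccc2)c(C)c1O | intermediate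
12 | methyl 4-benzyloxy-5-chloro-2-methoxy-3,6-dimethylbenzoate | COC(=O)c1c(C)c(Cl)c(OCc2ccccc2)c(C)c1OC | intermediate
13 | potassium 4-benzyloxy-5-chloro-2-methoxy-3,6-dimethylbenzoate | COc1c(C)c(OCc2ccccc2)c(Cl)c(C)c1C(=O)[O-].[K+] | intermediate
14 | 4-benzyloxy-5-chloro-2-methoxy-3,6-dimethylbenzoic acid | COc1c(C)c(OCc2ccccc2)c(Cl)c(C)c1C(=O)O | intermediate
15 | 4-benzyloxy-5-chloro-2-methoxy-3,6-dimethylbenzoic trifluoroacetic anhydride | COc1c(C)c(OCc2ccccc2)c(Cl)c(C)c1C(=O)OC(=O)C(F)(F)F | intermediate
16 | methyl 4-[(4-benzyloxy-5-chloro-2-methoxy-3,6-dimethylbenzoyl)oxy]-2-hydroxy-3,5,6-trimethylbenzoate | COC(=O)c1c(C)c(C)c(OC(=O)c2c(C)c(Cl)c(OCc3ccccc3)c(C)c2OC)c(C)c1O | intermediate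
17 | methyl 4-[(5-chloro-4-hydroxy-2-methoxy-3,6-dimethylbenzoyl)oxy]-2-hydroxy-3,5,6-trimethylbenzoate | COC(=O)c1c(C)c(C)c(OC(=O)c2c(C)c(Cl)c(O)c(C)c2OC)c(C)c1O | target

Total step count: 9.
Longest linear sequence: 6 steps (steps 4 to 9, from atraric acid 9). The ring A branch (steps 1 to 3) joins at step 8.

Steps most likely to fail

Step 3. The cycloaddition of a fully substituted diene with a β-methylated ynoate may be slower than decay of the diene. That decay runs by oxygen-to-carbon silyl shift and by protodesilylation with the methanol that is released, so conversion could stall. The fallback functionalizes an existing arene instead of building ring A. It sets out from atraric acid 9, whose only free position C5 is formylated by Rieche formylation (Cl2CHOCH3, TiCl4, CH2Cl2, 0 °C, aqueous work-up). This should give methyl 5-formyl-2,4-dihydroxy-3,6-dimethylbenzoate F1. The formyl group is then reduced to methyl by hydrogenolysis of the ortho-hydroxy aldehyde (H2, 10% Pd/C, AcOH–EtOAc, rt), which rejoins the route at 8.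

Step 8. Acyl transfer may stall because both partners carry two ortho substituents, and reversible trifluoroacetylation of the phenol would compete. The fallback replaces the acylium generated in the flask by a preformed acyl chloride and a preformed phenolate. It sets out from 14, which with (COCl)2 and catalytic DMF in CH2Cl2 should give 4-benzyloxy-5-chloro-2-methoxy-3,6-dimethylbenzoyl chloride F2. Separately, 8 is deprotonated at its more acidic, unchelated C4 hydroxyl with NaH (1 equiv, THF, 0 °C) to sodium 3-hydroxy-4-(methoxycarbonyl)-2,5,6-trimethylphenolate F3. Combining the two (THF, 0 °C to reflux) comes back to the route at 16.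

Step 9. Hydrodechlorination of ring B may run alongside debenzylation. The fallback moves the chlorination to the end, so that no C–Cl bond is present during the hydrogenolysis. It sets out from 9 and runs as follows:
- Benzylation as in step 5 gives methyl 4-benzyloxy-2-hydroxy-3,6-dimethylbenzoate F4.
- Methylation as in step 6 gives methyl 4-benzyloxy-2-methoxy-3,6-dimethylbenzoate F5.
- Saponification as in step 7 passes through potassium 4-benzyloxy-2-methoxy-3,6-dimethylbenzoate F6 to 4-benzyloxy-2-methoxy-3,6-dimethylbenzoic acid F7.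
- Coupling with 8 as in step 8 proceeds through 4-benzyloxy-2-methoxy-3,6-dimethylbenzoic trifluoroacetic anhydride F8 to methyl 4-[(4-benzyloxy-2-methoxy-3,6-dimethylbenzoyl)oxy]-2-hydroxy-3,5,6-trimethylbenzoate F9.
- Hydrogenolysis as in step 9 gives methyl 2-hydroxy-4-[(4-hydroxy-2-methoxy-3,6-dimethylbenzoyl)oxy]-3,5,6-trimethylbenzoate F10.
- C5' of F10 is the only aromatic C–H of the whole molecule and lies ortho to the free C4' hydroxyl, so SO2Cl2 (1.0 equiv, CH2Cl2–Et2O, 0 °C) should chlorinate there and reach the route again at 17.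

Further compounds
F1 | step 3 | methyl 5-formyl-2,4-dihydroxy-3,6-dimethylbenzoate | COC(=O)c1c(C)c(C=O)c(O)c(C)c1O
F2 | step 8 | 4-benzyloxy-5-chloro-2-methoxy-3,6-dimethylbenzoyl chloride | COc1c(C)c(OCc2ccccc2)c(Cl)c(C)c1C(Cl)=O
F3 | step 8 | sodium 3-hydroxy-4-(methoxycarbonyl)-2,5,6-trimethylphenolate | COC(=O)c1c(C)c(C)c([O-])c(C)c1O.[Na+]
F4 | step 9 | methyl 4-benzyloxy-2-hydroxy-3,6-dimethylbenzoate | COC(=O)c1c(C)cc(OCc2ccccc2)c(C)c1O
F5 | step 9 | methyl 4-benzyloxy-2-methoxy-3,6-dimethylbenzoate | COC(=O)c1c(C)cc(OCc2ccccc2)c(C)c1OC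
F6 | step 9 | potassium 4-benzyloxy-2-methoxy-3,6-dimethylbenzoate | COc1c(C)c(OCc2ccccc2)cc(C)c1C(=O)[O-].[K+]
F7 | step 9 | 4-benzyloxy-2-methoxy-3,6-dimethylbenzoic acid | COc1c(C)c(OCc2ccccc2)cc(C)c1C(=O)O
F8 | step 9 | 4-benzyloxy-2-methoxy-3,6-dimethylbenzoic trifluoroacetic anhydride | COc1c(C)c(OCc2ccccc2)cc(C)c1C(=O)OC(=O)C(F)(F)F
F9 | step 9 | methyl 4-[(4-benzyloxy-2-methoxy-3,6-dimethylbenzoyl)oxy]-2-hydroxy-3,5,6-trimethylbenzoate | COC(=O)c1c(C)c(C)c(OC(=O)c2c(C)cc(OCc3ccccc3)c(C)c2OC)c(C)c1O
F10 | step 9 | methyl 2-hydroxy-4-[(4-hydroxy-2-methoxy-3,6-dimethylbenzoyl)oxy]-3,5,6-trimethylbenzoate | COC(=O)c1c(C)c(C)c(OC(=O)c2c(C)cc(O)c(C)c2OC)c(C)c1O
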